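A closed, stirred vessel at fixed temperature holds starting material and reagent. Reagent turns starting material into intermediate B, and further reagent turns intermediate B into product, so the two steps compete for the same reagent.

| flask | starting material | reagent | remark | time |
|---|---|---|---|---|
| south-west | 0.43 M | 0.19 M | run made earlier |  |
| east | 0.43 M | 0.48 M | run made earlier |  |
| south | 0.43 M | 1.7 M | run made earlier |  |
| oak | 0.43 M | 0.408 M |  | 2.0 min |
| elm | 0.43 M | 0.150 M |  | 2.0 min |
| ash | 0.43 M | 1.50 M |  | 2.0 min |
| cedar | 0.43 M | 0.600 M |  | 2.0 min |
| alder | 0.43 M | 0.800 M |  | 2.0 min |

| run | time / s | product / % | starting material / % |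
|---|---|---|---|
| south-west | 10.0 | 0 | 71.4 |
| south-west | 20.0 | 0 | 63.3 |
| south-west | 50.0 | 0.6 | 56.9 |
| south-west | 120 | 0.9 | 56.4 |
| east | 30.0 | 3.6 | 16.7 |
| east | 60.0 | 7.0 | 8.3 |
| east | 90.0 | 8.9 | 5.9 |
| east | 120 | 10.0 | 4.4 |
| south | 30.0 | 38.5 | 1.3 |
| south | 60.0 | 60.9 | 1.2 |
| south | 90.0 | 74.2 | 0 |
| south | 120 | 82.5 | 0 |

(readings scatter by 0.5 percentage points)

- the analysis behind the earlier runs scatters by 0.5 percentage points, standard deviation
- steps thought possible: starting material + reagent <-> intermediate A; reagent + intermediate B -> product; starting material + reagent -> intermediate B

- the flasks put in order of amount of product, in percent of the starting material charged, best first, at 2.0 min (oak / elm / ash / cedar / alder)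
- the amount of product, in percent of the starting material charged of the flask you put first, at 2.0 min
- the amount of product, in percent of the starting material charged of the flask you put last, at 2.0 min

I leave intermediate A aside. The first south-west reading, reckoned second-order with both charges counted, gives a first-step constant of 0.294 /M/s. The south run between 60.0 s and 120 s, with reagent taken at its mean, gives a second-step constant of 0.0139 /M/s. Both are readings and carry the scatter. I carry their quotient, second over first, 0.0474, the selectivity factor. If I divide the two rates, reagent and time drop out: product forms per starting material consumed at this factor times intermediate B over starting material. Integrated over the consumed fraction x, product is the factor times (ln(1/(1−x)) − x).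

Now I turn the question round. For elm to send its reagent to product as readily as to intermediate B at the end, the factor would have to equal starting material over intermediate B there. Reagent is elm's limiting reagent, so x reaches about 0.349 and the factor needed is 1.87, which is 39.4 times the one read. So I commit to 0.380% for elm.

The forecast gives ash > alder > cedar > oak > elm, with 76% first and 0.4% last, on the ground that “Product should therefore rise steadily with reagent”.

The flasks give ash > alder > cedar > oak > elm, with 76.6% in ash and 0.389% in elm.

    starting material + reagent ⇌ intermediate A (K = 1.60 /M, k = 0.00720 /M/s)
    reagent + intermediate B → product (k = 0.0150 /M/s)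
    starting material + reagent → intermediate B (k = 0.290 /M/s)

Take a neighbour of elm with the same reagent but starting material cut to 0.26 M. There x reaches about 0.577, so the factor needed is 0.733, which is 15.5 times the carried one. The same reckoning gives 1.34% of that flask's charge. The neighbour gives 1.29% of product at 2.00 min, with 44.1% of its starting material left.

(The runs are calculated with made-up constants, and the scatter is random.)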